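Presumed biogenesis: a nor‑guaiazulene unit, oxygenated on its five‑membered ring and bonded through C2 to C3 of guaiazulene, contracts its seven‑membered ring oxidatively, one ring carbon leaving as the formyl group (azulene → 4‑formylinden‑1‑one).
Disconnection 1 (last step): the benzene ring and CHO of the target come from the seven‑membered ring of 2‑(guaiazulen‑3‑yl)‑3,8‑dimethylazulen‑1‑ol, with C4 extruded as CHO onto C5.
Disconnection 2: that seven‑membered ring comes from a [6+4] union of a cyclopentenone‑derived 6‑aminofulvene with thiophene 1,1‑dioxide.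
Disconnection 3: the aminofulvene precursor comes from 2‑(guaiazulen‑3‑yl)‑3‑methylcyclopent‑2‑enone, itself from guaiazulene and 2‑bromo‑3‑methylcyclopent‑2‑enone (C–C union first).
Ring order: the guaiazulene rings and the cyclopentenone ring are bought; the seven‑membered ring is made in step 3; the benzene ring is made last, by ring contraction, in step 4.

Assumption: the target has no stereocentre and no configurationally defined axis, so it is one achiral compound and no enantiocontrol is needed. "Guaiazulen‑3‑yl" below means 5‑isopropyl‑3,8‑dimethylazulen‑1‑yl.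

Step 1
Reactants: 1 guaiazulene (7‑isopropyl‑1,4‑dimethylazulene); 2 2‑bromo‑3‑methylcyclopent‑2‑en‑1‑one
Product: 3 2‑(guaiazulen‑3‑yl)‑3‑methylcyclopent‑2‑en‑1‑one
Conditions: Pd(OAc)2 (2 mol %), KOAc (2 equiv), DMAc, 120 °C, Ar
Reagents that add atoms: none
Why: Pd‑catalysed direct C–H coupling (direct arylation type): the α‑bromoenone adds oxidatively to zerovalent palladium, acetate‑assisted palladation takes place at C3, the only free and most nucleophilic five‑ring carbon of guaiazulene, and reductive elimination gives the C2–C3' bond without pre‑metalating the azulene.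

Step 2
Reactants: 3 2‑(guaiazulen‑3‑yl)‑3‑methylcyclopent‑2‑en‑1‑one; 4 N,N‑dimethylacetamide dimethyl acetal
Product: 5 (E)‑5‑[1‑(dimethylamino)ethylidene]‑2‑(guaiazulen‑3‑yl)‑3‑methylcyclopent‑2‑en‑1‑one
Conditions: 4 (3 equiv), toluene, 90 °C, MeOH distilled off
Reagents that add atoms: none
Why: Amide‑acetal condensation (enaminone formation): C5 is the only α‑methylene of the ketone and condenses with loss of two methanol, which places the future C7 carbon and its methyl group next to the carbonyl, while the much less acidic 4‑methyl group of the guaiazulene part reacts only at far higher temperature.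

Step 3
Reactants: 5 (E)‑5‑[1‑(dimethylamino)ethylidene]‑2‑(guaiazulen‑3‑yl)‑3‑methylcyclopent‑2‑en‑1‑one; 6 trans‑3,4‑dibromotetrahydrothiophene 1,1‑dioxide
Product: 9 2‑(guaiazulen‑3‑yl)‑3,8‑dimethylazulen‑1‑ol, via thiophene 1,1‑dioxide 7 (not isolated), via bridged sulfone 8 (not isolated)
Conditions: 6 (2 equiv, slow addition), DBU (5 equiv), degassed MeCN, 0 → 70 °C, Ar; degassed aq. NH4Cl, quick filtration through deactivated silica under Ar
Reagents that add atoms: none
Why: Proposed new method: DBU eliminates two HBr from 6 to give thiophene 1,1‑dioxide and deprotonates C4 of 5 to the 1‑oxido‑6‑(dimethylamino)fulvene, whose 6π system adds across C2/C5 of the electron‑poor diene sulfone ([6+4] cycloaddition, possible only at C4 and the amino carbon, so the regiochemistry is fixed); β‑elimination of dimethylamine from the resulting enolate gives 8, and cheletropic loss of SO2 followed by enolisation gives the aromatic azulenol 9, whose C2 and C3 are blocked against oxidative coupling, so it survives a quick oxygen‑free isolation and is carried into step 4 the same day; the closest known reaction is the [6+4] azulene synthesis from 6‑aminofulvenes and thiophene 1,1‑dioxides.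

Step 4
Reactants: 9 2‑(guaiazulen‑3‑yl)‑3,8‑dimethylazulen‑1‑ol
Product: 12 3,7‑dimethyl‑2‑[3,8‑dimethyl‑5‑(propan‑2‑yl)azulen‑1‑yl]‑1‑oxo‑1H‑indene‑4‑carbaldehyde, via oxoazulenium ion 10 (not isolated), via hydroperoxide 11 (not isolated)
Conditions: chloranil (1.05 equiv), AcOH–CH2Cl2, −20 °C, Ar; then 30 % aq. H2O2 (5 equiv), 0 °C → rt
Reagents that add atoms: hydrogen peroxide (OO)
Why: Proposed new method: chloranil (too weak an oxidant to touch the guaiazulene part) can only remove two electrons and a proton from the blocked azulenol 9 to give the acyl‑tropylium‑type cation 10; hydrogen peroxide adds reversibly to the seven‑membered ring, and the C4 adduct 11 closes to its norcaradiene and undergoes heterolytic, Grob‑type fragmentation (O–O heterolysis with cleavage of the C4–C3a bond, the only cleavage that leaves a cation stabilised by the guaiazulenyl group), so C4 is extruded as the formyl group on C5 and proton loss gives the benzene ring; the closest known reaction is the oxidation of tropylium salts to benzaldehyde with hydrogen peroxide, the laboratory counterpart of the presumed biogenetic contraction.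

Compound list
1 | guaiazulene (7‑isopropyl‑1,4‑dimethylazulene) | c1cc(C)c2cc(C(C)C)ccc(C)c1-2 | starting material
2 | 2‑bromo‑3‑methylcyclopent‑2‑en‑1‑one | CC1=C(Br)C(=O)CC1 | starting material
3 | 2‑(guaiazulen‑3‑yl)‑3‑methylcyclopent‑2‑en‑1‑one | CC1=C(-c2cc(C)c3cc(C(C)C)ccc(C)c2-3)C(=O)CC1 | intermediate
4 | N,N‑dimethylacetamide dimethyl acetal (1,1‑dimethoxy‑N,N‑dimethylethanamine) | CC(OC)(OC)N(C)C | starting material
5 | (E)‑5‑[1‑(dimethylamino)ethylidene]‑2‑(guaiazulen‑3‑yl)‑3‑methylcyclopent‑2‑en‑1‑one (push–pull alkene, geometry lost in step 3) | CN(C)/C(C)=C1\CC(C)=C(-c2cc(C)c3cc(C(C)C)ccc(C)c2-3)C1=O | intermediate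
6 | trans‑3,4‑dibromotetrahydrothiophene 1,1‑dioxide (racemic, one enantiomer drawn) | Br[C@H]1CS(=O)(=O)C[C@@H]1Br | starting material
7 | thiophene 1,1‑dioxide | O=S1(=O)C=CC=C1 | intermediate (not isolated)
8 | bridged sulfone: 2‑(guaiazulen‑3‑yl)‑3,8‑dimethyl‑3a,4,7‑trihydroazulen‑1‑one with an SO2 bridge from C4 to C7 (C2=C3, C5=C6, C8=C8a; both C3a epimers, all stereocentres lost in the same flask) | O=C1C(-c2cc(C)c3cc(C(C)C)ccc(C)c2-3)=C(C)C2C1=C(C)C1C=CC2S1(=O)=O | intermediate (not isolated)
9 | 2‑(guaiazulen‑3‑yl)‑3,8‑dimethylazulen‑1‑ol (air‑sensitive, handled under Ar) | Oc1c(-c2cc(C)c3cc(C(C)C)ccc(C)c2-3)c(C)c2ccccc(C)c1-2 | intermediate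
10 | 2‑(guaiazulen‑3‑yl)‑3,8‑dimethyl‑1‑oxo‑1H‑azulenium ion (counter‑ion: tetrachlorohydroquinone monoanion) | O=C1C(-c2cc(C)c3cc(C(C)C)ccc(C)c2-3)=C(C)C2=CC=CC=C(C)[C+]12 | intermediate (not isolated)
11 | (±)‑2‑(guaiazulen‑3‑yl)‑4‑hydroperoxy‑3,8‑dimethylazulen‑1(4H)‑one | O=C1C(-c2cc(C)c3cc(C(C)C)ccc(C)c2-3)=C(C)C2=C1C(C)=CC=CC2OO | intermediate (not isolated)
12 | 3,7‑dimethyl‑2‑[3,8‑dimethyl‑5‑(propan‑2‑yl)azulen‑1‑yl]‑1‑oxo‑1H‑indene‑4‑carbaldehyde (achiral) | CC1=C(c2cc(C)c3cc(C(C)C)ccc(C)c2-3)C(=O)c2c(C)ccc(C=O)c21 | target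

The four starting materials (1, 2, 4, 6) are inexpensive catalogue chemicals.

Total step count: 4. Longest linear sequence: 4 steps (1 → 3 → 5 → 9 → 12).

Steps most likely to fail

Step 4 (oxidative ring contraction): hydrogen peroxide may add at C6 or C8 instead of C4, or the azulenol may over‑oxidise or decompose before the cation forms. The fallback sets out from 1 and comes back at 12, taking the benzene ring from an arene instead. 4‑Bromotoluene and crotonyl chloride (AlCl3, then AlCl3–NaCl, 140 °C; Friedel–Crafts acylation and cyclialkylation) give (±)‑4‑bromo‑3,7‑dimethylindan‑1‑one F1. SeO2 (dioxane–H2O, reflux) gives (±)‑4‑bromo‑3,7‑dimethylindane‑1,2‑dione F2. Guaiazulene 1 attacks the C2 carbonyl of F2 with its C3 and water is lost towards C3 (AcOH, 50 °C) to give 4‑bromo‑2‑(guaiazulen‑3‑yl)‑3,7‑dimethylinden‑1‑one F3. Reductive carbonylation of F3 (Pd(OAc)2, di(1‑adamantyl)‑n‑butylphosphine, CO/H2, TMEDA, toluene, 100 °C) gives 12.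

Step 3 ([6+4] annulation of an oxido‑aminofulvene): the fulvenolate may not form cleanly, thiophene 1,1‑dioxide may dimerise first, or the free azulenol may not survive isolation. The fallback sets out from 3 and comes back at 9, using a Ziegler–Hafner annulation that delivers the azulenol in silyl‑protected, storable form. 3 is silylated (TBSOTf, Et3N, CH2Cl2, 0 °C) to 2‑(tert‑butyldimethylsilyloxy)‑3‑(guaiazulen‑3‑yl)‑4‑methylcyclopenta‑1,3‑diene F4. 2‑Methylpyridine and 1‑chloro‑2,4‑dinitrobenzene (neat, 100 °C) give 1‑(2,4‑dinitrophenyl)‑2‑methylpyridinium chloride F5, which dimethylamine opens to N‑[(3E,5E)‑6‑(dimethylamino)hexa‑3,5‑dien‑2‑ylidene]‑N‑methylmethanaminium chloride F6. The potassium cyclopentadienide of F4 (KN(SiMe3)2, THF, −78 °C) attacks the unsubstituted end of F6 through the ring carbon next to C–CH3, because the silyloxy group shields the other one. Heating (pyridine, 115 °C) closes the seven‑membered ring with loss of dimethylamine to give 1‑(tert‑butyldimethylsilyloxy)‑2‑(guaiazulen‑3‑yl)‑3,8‑dimethylazulene F7. Bu4NF (degassed THF, 0 °C, Ar) then gives 9, which is taken straight into step 4.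

Step 1 (direct C–H coupling): the coupling may go at C2 of guaiazulene or the bromoenone may decompose. The fallback sets out from 1 and comes back at 3, using an acid‑catalysed Friedel–Crafts hydroxyalkylation and dehydration of 1 with commercial 3‑methylcyclopentane‑1,2‑dione (TsOH, toluene, 80 °C, water removed). Guaiazulene attacks the C2 carbonyl of the diketo tautomer and water is lost towards C3. The 5‑methyl regioisomer, if formed, is removed by chromatography. This fallback makes no new compound (F0).

Further compounds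
F1 | step 4 | (±)‑4‑bromo‑3,7‑dimethylindan‑1‑one | CC1CC(=O)c2c(C)ccc(Br)c21
F2 | step 4 | (±)‑4‑bromo‑3,7‑dimethylindane‑1,2‑dione | CC1C(=O)C(=O)c2c(C)ccc(Br)c21
F3 | step 4 | 4‑bromo‑2‑(guaiazulen‑3‑yl)‑3,7‑dimethylinden‑1‑one | CC1=C(-c2cc(C)c3cc(C(C)C)ccc(C)c2-3)C(=O)c2c(C)ccc(Br)c21
F4 | step 3 | 2‑(tert‑butyldimethylsilyloxy)‑3‑(guaiazulen‑3‑yl)‑4‑methylcyclopenta‑1,3‑diene | CC1=C(-c2cc(C)c3cc(C(C)C)ccc(C)c2-3)C(O[Si](C)(C)C(C)(C)C)=CC1
F5 | step 3 | 1‑(2,4‑dinitrophenyl)‑2‑methylpyridinium chloride | Cc1cccc[n+]1-c1ccc(cc1[N+](=O)[O-])[N+](=O)[O-].[Cl-]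
F6 | step 3 | N‑[(3E,5E)‑6‑(dimethylamino)hexa‑3,5‑dien‑2‑ylidene]‑N‑methylmethanaminium chloride | CC(=[N+](C)C)/C=C/C=C/N(C)C.[Cl-]
F7 | step 3 | 1‑(tert‑butyldimethylsilyloxy)‑2‑(guaiazulen‑3‑yl)‑3,8‑dimethylazulene | CC(C)(C)[Si](C)(C)Oc1c(-c2cc(C)c3cc(C(C)C)ccc(C)c2-3)c(C)c2ccccc(C)c1-2
F0 | step 1 | none | none
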